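**Retrosynthetic overview**
- Last step: methanolysis of two acetates and one aryl silyl ether from the fully assembled threo adduct.
- C7–aryl bond: chelation-controlled addition of the ring A Grignard reagent to an (R)-2-aryloxy-3-acetoxypropanal; this sets C7.
- C8: a lipase tells apart the two enantiotopic CH2OH arms of a mirror-symmetric 2-aryloxypropane-1,3-diol (key step); the arm left free is then oxidised to the aldehyde.
- Prochiral diol: ring B phenol + diethyl chloromalonate, then LiAlH4; the phenol comes from 4-allyl-2,6-dimethoxyphenol by hydroboration.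
- No ring is formed; rings A and B are bought as 4-bromo-2,6-dimethoxyphenol and 4-allyl-2,6-dimethoxyphenol.

Assumption: the SMILES is read as the threo (7R,8R) isomer, (1R,2R)-1-(4-hydroxy-3,5-dimethoxyphenyl)-2-[4-(3-hydroxypropyl)-2,6-dimethoxyphenoxy]propane-1,3-diol (C7 = benzylic carbinol, C8 = aryl ether carbon, C9 = CH2OH), and the lipase is taken to acetylate the pro-S arm as it does with 2-O-benzylglycerol (to be confirmed on 7 by Mosher ester analysis).

**Route**

Step 1
Reactants: 1 4-allyl-2,6-dimethoxyphenol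
Product: 3 4-(3-hydroxypropyl)-2,6-dimethoxyphenol, via B-alkyl-9-BBN adduct 2 (not isolated)
Conditions: 9-BBN (2.2 equiv), THF, 0 °C to rt; then NaOH (3 M aq), H2O2 (30%), 0 °C
Reagents that add atoms: hydrogen peroxide, OO
Why: Brown hydroboration–oxidation; 9-BBN puts boron on the terminal allyl carbon (anti-Markovnikov) and alkaline peroxide replaces it by OH, the extra borane covers the phenolic O–H, and no stereocentre is formed.

Step 2
Reactants: 3 4-(3-hydroxypropyl)-2,6-dimethoxyphenol; 4 diethyl chloromalonate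
Product: 5 diethyl 2-[4-(3-hydroxypropyl)-2,6-dimethoxyphenoxy]propanedioate
Conditions: K2CO3 (1.5 equiv), DMF (degassed), rt to 50 °C
Reagents that add atoms: none
Why: Williamson ether synthesis; carbonate deprotonates only the phenol so the side-chain alcohol stays free, and the doubly ester-activated secondary chloride is a good SN2 partner for the hindered phenoxide (chloride rather than bromide limits halophilic oxidation of the electron-rich phenoxide).

Step 3
Reactants: 5 diethyl 2-[4-(3-hydroxypropyl)-2,6-dimethoxyphenoxy]propanedioate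
Product: 6 2-[4-(3-hydroxypropyl)-2,6-dimethoxyphenoxy]propane-1,3-diol
Conditions: LiAlH4 (3 equiv), THF, 0 °C to rt; H2O, NaOH (15% aq) work-up
Reagents that add atoms: none
Why: LiAlH4 ester reduction turns both esters into CH2OH and gives a diol with a mirror plane through C-2, whose two hydroxymethyl arms are enantiotopic.

Step 4 (key step)
Reactants: 6 2-[4-(3-hydroxypropyl)-2,6-dimethoxyphenoxy]propane-1,3-diol
Product: 7 3-{4-[(2S)-1-(acetyloxy)-3-hydroxypropan-2-yl]oxy-3,5-dimethoxyphenyl}propyl acetate
Conditions: Amano lipase PS (immobilised Burkholderia cepacia lipase), vinyl acetate (5 equiv), THF/t-BuOMe 1:3, 25 °C, stopped at the diacetate (HPLC)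
Reagents that add atoms: vinyl acetate, CC(=O)OC=C
Why: lipase-catalysed irreversible transesterification (enzymatic desymmetrization of a prochiral 2-O-substituted glycerol); the remote propanol is acetylated unselectively and so protected at no cost, then the enzyme acetylates only the pro-S CH2OH arm, which breaks the mirror symmetry and fixes C-2 as S (the future C8), while the minor enantiomer is over-acetylated faster to the achiral triacetate and this raises the ee.

Step 5
Reactants: 7 3-{4-[(2S)-1-(acetyloxy)-3-hydroxypropan-2-yl]oxy-3,5-dimethoxyphenyl}propyl acetate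
Product: 8 3-{4-[(2R)-1-(acetyloxy)-3-oxopropan-2-yl]oxy-3,5-dimethoxyphenyl}propyl acetate
Conditions: Dess–Martin periodinane (1.3 equiv), NaHCO3, CH2Cl2, 0 °C, 1 h; used crude at once
Reagents that add atoms: none
Why: Dess–Martin oxidation under buffered, base-free conditions gives the α-aryloxy aldehyde without epimerising C8 or eliminating the β-acetate; the label changes from S to R only because CHO now outranks CH2OAc.

Step 6
Reactants: 9 4-bromo-2,6-dimethoxyphenol
Product: 10 (4-bromo-2,6-dimethoxyphenoxy)(tert-butyl)dimethylsilane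
Conditions: TBSCl (1.3 equiv), imidazole (2.5 equiv), DMF, rt to 40 °C
Reagents that add atoms: tert-butyldimethylsilyl chloride, CC(C)(C)[Si](C)(C)Cl
Why: silyl ether formation through the N-silylimidazolium (Corey conditions) masks the acidic phenol so that the aryl Grignard reagent can be made.

Step 7
Reactants: 8 3-{4-[(2R)-1-(acetyloxy)-3-oxopropan-2-yl]oxy-3,5-dimethoxyphenyl}propyl acetate; 10 (4-bromo-2,6-dimethoxyphenoxy)(tert-butyl)dimethylsilane
Product: 12 (2R,3R)-2-{4-[3-(acetyloxy)propyl]-2,6-dimethoxyphenoxy}-3-{4-[(tert-butyldimethylsilyl)oxy]-3,5-dimethoxyphenyl}-3-hydroxypropyl acetate, via arylmagnesium bromide 11 (not isolated)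
Conditions: 10 (1.5 equiv), Mg turnings (I2 cat.), THF (1 M), 45 °C; added to 8 + MgBr2·OEt2 (2 equiv), CH2Cl2, −78 °C, 2 h; sat. aq NH4Cl at −78 °C
Reagents that add atoms: none
Why: Grignard addition under Cram-chelate control; Mg bridges the aldehyde oxygen and the α-aryl ether oxygen (twisted out of conjugation by its two ortho OMe groups and so Lewis basic, while the acetate chelates poorly), aryl attacks C7 on the face opposite CH2OAc and gives the 7,8-syn (threo) adduct, 7R from 8R, and at −78 °C the aldehyde reacts far faster than the acetates.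

Step 8
Reactants: 12 (2R,3R)-2-{4-[3-(acetyloxy)propyl]-2,6-dimethoxyphenoxy}-3-{4-[(tert-butyldimethylsilyl)oxy]-3,5-dimethoxyphenyl}-3-hydroxypropyl acetate
Product: 13 (1R,2R)-1-(4-hydroxy-3,5-dimethoxyphenyl)-2-[4-(3-hydroxypropyl)-2,6-dimethoxyphenoxy]propane-1,3-diol
Conditions: K2CO3 (0.5 equiv), MeOH, rt, 6 h; AcOH to pH 6
Reagents that add atoms: none
Why: base-catalysed methanolysis (Zemplén-type transesterification) removes both acetates and methoxide also cleaves the phenolic silyl ether because the phenoxide leaves silicon easily; at room temperature without acid neither the benzylic alcohol (no quinone methide) nor C8 is touched.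

**Compound list**
1 | 4-allyl-2,6-dimethoxyphenol | C=CCc1cc(OC)c(O)c(OC)c1 | starting material
2 | 9-[3-(4-hydroxy-3,5-dimethoxyphenyl)propyl]-9-borabicyclo[3.3.1]nonane | COc1cc(CCCB2C3CCCC2CCC3)cc(OC)c1O | intermediate
3 | 4-(3-hydroxypropyl)-2,6-dimethoxyphenol | COc1cc(CCCO)cc(OC)c1O | intermediate
4 | diethyl 2-chloropropanedioate (diethyl chloromalonate) | CCOC(=O)C(Cl)C(=O)OCC | starting material
5 | diethyl 2-[4-(3-hydroxypropyl)-2,6-dimethoxyphenoxy]propanedioate | CCOC(=O)C(Oc1c(OC)cc(CCCO)cc1OC)C(=O)OCC | intermediate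
6 | 2-[4-(3-hydroxypropyl)-2,6-dimethoxyphenoxy]propane-1,3-diol | OCC(CO)Oc1c(OC)cc(CCCO)cc1OC | intermediate
7 | 3-{4-[(2S)-1-(acetyloxy)-3-hydroxypropan-2-yl]oxy-3,5-dimethoxyphenyl}propyl acetate | OC[C@@H](COC(C)=O)Oc1c(OC)cc(CCCOC(C)=O)cc1OC | intermediate
8 | 3-{4-[(2R)-1-(acetyloxy)-3-oxopropan-2-yl]oxy-3,5-dimethoxyphenyl}propyl acetate | O=C[C@@H](COC(C)=O)Oc1c(OC)cc(CCCOC(C)=O)cc1OC | intermediate
9 | 4-bromo-2,6-dimethoxyphenol | COc1cc(Br)cc(OC)c1O | starting material
10 | (4-bromo-2,6-dimethoxyphenoxy)(tert-butyl)dimethylsilane | COc1cc(Br)cc(OC)c1O[Si](C)(C)C(C)(C)C | intermediate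
11 | {4-[(tert-butyldimethylsilyl)oxy]-3,5-dimethoxyphenyl}magnesium bromide | COc1cc([Mg]Br)cc(OC)c1O[Si](C)(C)C(C)(C)C | intermediate
12 | (2R,3R)-2-{4-[3-(acetyloxy)propyl]-2,6-dimethoxyphenoxy}-3-{4-[(tert-butyldimethylsilyl)oxy]-3,5-dimethoxyphenyl}-3-hydroxypropyl acetate | COc1cc(cc(OC)c1O[Si](C)(C)C(C)(C)C)[C@@H](O)[C@@H](COC(C)=O)Oc1c(OC)cc(CCCOC(C)=O)cc1OC | intermediate
13 | (1R,2R)-1-(4-hydroxy-3,5-dimethoxyphenyl)-2-[4-(3-hydroxypropyl)-2,6-dimethoxyphenoxy]propane-1,3-diol | COc1cc([C@@H](O)[C@@H](CO)Oc2c(OC)cc(CCCO)cc2OC)cc(OC)c1O | target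

**Totals**
Total steps: 8. Longest linear sequence: 7 (steps 1, 2, 3, 4, 5, 7, 8).

**Steps most likely to fail**

Step 7. The threo:erythro ratio may be low if Felkin–Anh attack competes with the chelate, and the acetates may be attacked. The fallback sets out from 8 and the Grignard reagent 11 and comes back to the route at 12. Reagent 11 is transmetalated with ClTi(OiPr)3 (THF, −78 °C) to the aryltitanium triisopropoxide F1, which is added to 8 in toluene at 0 °C with Ti(OiPr)4 and 10 mol % H8-BINOL. The ligand enantiomer that delivers aryl to the Re face of the aldehyde is used. C7 is then set by the catalyst and not by chelation to the substrate, and the non-basic titanium reagent leaves the acetates alone.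

Step 4. The enzyme may select the other arm or give low ee with the bulky aryloxy group, and the monoacetate can racemise by 1,3-acyl shift if not kept neutral. The fallback sets out from 6 and comes back to the route at 13. Diol 6 is desymmetrised without an enzyme, using a dinuclear zinc catalyst (ProPhenol ligand 5 mol %, Et2Zn 10 mol %) and vinyl benzoate in toluene at −15 °C. The ligand enantiomer that selects the pro-S arm is used (both are sold), and this gives the (S)-dibenzoate mono-alcohol F2. Dess–Martin oxidation as in step 5 gives the (R)-aldehyde dibenzoate F3. Addition of 11 as in step 7 gives the threo dibenzoate adduct F4; the benzoates resist the Grignard reagent better than acetates. K2CO3 in MeOH at 40 °C then gives 13.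

Step 2. The hindered, easily oxidised phenoxide may give halophilic or C-alkylation side products with the halomalonate. The fallback sets out from 1 and comes back to the route at 6 in the same number of steps. Mitsunobu etherification of 1 with 2,2-dimethyl-1,3-dioxan-5-ol (PPh3, DIAD, THF, 0 °C to rt) gives the acetonide ether 5-(4-allyl-2,6-dimethoxyphenoxy)-2,2-dimethyl-1,3-dioxane F5. Hydrolysis with 80% aqueous AcOH at 40 °C gives 2-(4-allyl-2,6-dimethoxyphenoxy)propane-1,3-diol F6. Hydroboration–oxidation as in step 1 (9-BBN; NaOH, H2O2) then gives 6.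

**Further compounds**
F1 | step 7 | [4-(tert-butyldimethylsilyloxy)-3,5-dimethoxyphenyl]tri(propan-2-yloxy)titanium | COc1cc(cc(OC)c1O[Si](C)(C)C(C)(C)C)[Ti](OC(C)C)(OC(C)C)OC(C)C
F2 | step 4 | 3-{4-[(2S)-1-(benzoyloxy)-3-hydroxypropan-2-yl]oxy-3,5-dimethoxyphenyl}propyl benzoate | OC[C@@H](COC(=O)c1ccccc1)Oc1c(OC)cc(CCCOC(=O)c2ccccc2)cc1OC
F3 | step 4 | 3-{4-[(2R)-1-(benzoyloxy)-3-oxopropan-2-yl]oxy-3,5-dimethoxyphenyl}propyl benzoate | O=C[C@@H](COC(=O)c1ccccc1)Oc1c(OC)cc(CCCOC(=O)c2ccccc2)cc1OC
F4 | step 4 | (2R,3R)-2-{4-[3-(benzoyloxy)propyl]-2,6-dimethoxyphenoxy}-3-{4-[(tert-butyldimethylsilyl)oxy]-3,5-dimethoxyphenyl}-3-hydroxypropyl benzoate | COc1cc(cc(OC)c1O[Si](C)(C)C(C)(C)C)[C@@H](O)[C@@H](COC(=O)c1ccccc1)Oc1c(OC)cc(CCCOC(=O)c2ccccc2)cc1OC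
F5 | step 2 | 5-(4-allyl-2,6-dimethoxyphenoxy)-2,2-dimethyl-1,3-dioxane | C=CCc1cc(OC)c(OC2COC(C)(C)OC2)c(OC)c1
F6 | step 2 | 2-(4-allyl-2,6-dimethoxyphenoxy)propane-1,3-diol | C=CCc1cc(OC)c(OC(CO)CO)c(OC)c1
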